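**Retrosynthetic overview**

1. The target 20 is the deca-O-benzyl ether 19 after global debenzylation. Its three trans-2,3-diaryl-2,3-dihydrobenzofurans (each numbered O1, C2, C3, C3a, C4–C7, C7a) are called ring A (carries the 3,5-dihydroxyphenyl group), ring B (central) and ring C (carries the 3,4-dihydroxystyryl group).
2. Each ring is cut at O1–C2 and C3a–C3 into an E-stilbene and the same building block, 2-acetyl-6-benzyloxy-1,4-benzoquinone 5, joined by an enantioselective quinone–alkene formal [3+2] cycloaddition. The acetyl group on C4 and the extra hydroxyl on C5 of each adduct are then converted (double triflation, palladium–formate reduction, Heck arylation) into the next E-stilbene.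
3. Order of ring formation: ring A (step 4, from tri-O-benzylresveratrol), ring B (step 8), ring C (step 12); the catechol styryl arm is attached last (step 15).
4. Enabling feature: in ring A the benzo carbon C5 (para to C7a, between C4 and C6) carries only H, and C4 carries the carbon that becomes C3 of ring B. The benzo ring can therefore enter as a para-quinone (C7a=O and C5=O) with an acyl group on C4: C3a is then the β-carbon of two carbonyl groups, the C7a oxygen is the internal nucleophile, and the 4-oxygenated phenyl group on C2 stabilises the cation. Rings B and C have the same pattern.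

Key step: step 4

Assumption: the (4S,4'S)-ligand is taken to give the (2R,3R) ring and the (4R,4'R)-ligand the (2S,3S) ring; if the sense of induction is the reverse, the two ligands change places in steps 4, 8 and 12.

Abbreviations in names: triflate/triflyl = trifluoromethanesulfonate/trifluoromethylsulfonyl; A-yl = (2R,3R)-6-(benzyloxy)-2-[4-(benzyloxy)phenyl]-3-[3,5-bis(benzyloxy)phenyl]-2,3-dihydro-1-benzofuran-4-yl; BA-yl = (2S,3S)-3-(A-yl)-6-(benzyloxy)-2-[4-(benzyloxy)phenyl]-2,3-dihydro-1-benzofuran-4-yl.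

**Route**

Step 1
Reactants: 1 resveratrol
Product: 2 (E)-1,3-bis(benzyloxy)-5-{2-[4-(benzyloxy)phenyl]ethenyl}benzene
Conditions: BnBr (3.3 equiv), K2CO3, DMF, 60 °C
Reagents that add atoms: benzyl bromide, BrCc1ccccc1
Why: Williamson ether synthesis on the three phenoxides should give the tribenzyl ether without touching the E-alkene; no stereocentre is involved.

Step 2
Reactants: 3 1-(3,5-dihydroxyphenyl)ethan-1-one
Product: 4 1-[3-(benzyloxy)-5-hydroxyphenyl]ethan-1-one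
Conditions: BnBr (1.0 equiv), K2CO3 (1.1 equiv), acetone, 56 °C
Reagents that add atoms: benzyl bromide, BrCc1ccccc1
Why: Williamson mono-etherification of one of two equivalent phenols is statistical, so the monobenzyl ether should be the main product and is separated from the diol (recycled) and the dibenzyl ether; no stereocentre is involved.

Step 3
Reactants: 4 1-[3-(benzyloxy)-5-hydroxyphenyl]ethan-1-one
Product: 5 2-acetyl-6-(benzyloxy)cyclohexa-2,5-diene-1,4-dione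
Conditions: K2[ON(SO3)2] (2.5 equiv), KH2PO4 buffer, acetone/H2O, 0 to 20 °C; used at once
Reagents that add atoms: potassium nitrosodisulfonate, [K+].[K+].[O]N(S(=O)(=O)[O-])S(=O)(=O)[O-]
Why: Teuber oxidation, in which the nitrosodisulfonate radical oxidises the free phenol at its unsubstituted para position (between the acetyl and benzyloxy groups) to the para-quinone while the benzyl ether and ketone are inert; no stereocentre is involved.

Step 4
Reactants: 5 2-acetyl-6-(benzyloxy)cyclohexa-2,5-diene-1,4-dione; 2 (E)-1,3-bis(benzyloxy)-5-{2-[4-(benzyloxy)phenyl]ethenyl}benzene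
Product: 6 1-{(2R,3R)-6-(benzyloxy)-2-[4-(benzyloxy)phenyl]-3-[3,5-bis(benzyloxy)phenyl]-5-hydroxy-2,3-dihydro-1-benzofuran-4-yl}ethan-1-one
Conditions: Cu(OTf)2 (10 mol %), 2,2'-(propane-2,2-diyl)bis[(4S)-4-tert-butyl-4,5-dihydro-1,3-oxazole] (11 mol %), 4 Å molecular sieves, CH2Cl2, −78 to −40 °C
Reagents that add atoms: none
Why: The Cu(OTf)2–bis(oxazoline) complex (divalent copper) binds 5 through the C1 carbonyl and the acetyl oxygen, so that quinone C3 becomes a doubly activated Michael acceptor, and the alkene of 2 attacks it with the carbon that carries the 3,5-bis(benzyloxy)phenyl group because only its neighbour can hold the positive charge as a 4-benzyloxybenzyl (para-quinone methide) cation. The C4 carbonyl oxygen, made electron-rich by the 6-benzyloxy group as part of a vinylogous ester, then closes the dihydrofuran ring on this cation in a 5-exo-trig mode and loss of the C3 proton aromatises the six-membered ring, so that the C3a–C3 and O1–C2 bonds of ring A form in one operation. The closest known reaction type is the Lewis acid-catalysed formal [3+2] cycloaddition of 2-acyl- and 2-alkoxycarbonyl-1,4-benzoquinones with styrenes and 1-arylpropenes, which has enantioselective variants with chiral copper and titanium Lewis acids. C3 is set under catalyst control, the tert-butyl groups of the ligand leaving one face of the chelated quinone open to one enantioface of the alkene, and C2 is set in the ring closure, where the 4-benzyloxyphenyl group takes the side opposite to the C3 aryl group (trans, which is also the more stable isomer and stays reachable through reversible ionisation of the benzylic C2–O1 bond). The step needs site selectivity on the quinone (C3 and not C5, secured by the acetyl group and the deactivating 6-benzyloxy group), regioselectivity on the alkene (secured by the para-oxygen of the future C2 aryl group), closure through O4 and not through the acetyl oxygen (the hetero-Diels–Alder adduct is not aromatic and should revert by ionisation to the aromatic product) and enantioface selectivity (ligand).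

Step 5
Reactants: 6 1-{(2R,3R)-6-(benzyloxy)-2-[4-(benzyloxy)phenyl]-3-[3,5-bis(benzyloxy)phenyl]-5-hydroxy-2,3-dihydro-1-benzofuran-4-yl}ethan-1-one
Product: 7 (2R,3R)-6-(benzyloxy)-2-[4-(benzyloxy)phenyl]-3-[3,5-bis(benzyloxy)phenyl]-4-[1-(triflyloxy)ethenyl]-2,3-dihydro-1-benzofuran-5-yl triflate
Conditions: KN(SiMe3)2 (2.4 equiv), THF, −78 °C; then N-(5-chloropyridin-2-yl)-1,1,1-trifluoro-N-(trifluoromethylsulfonyl)methanesulfonamide (2.5 equiv), −78 to 0 °C; NH4Cl work-up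
Reagents that add atoms: N-(5-chloropyridin-2-yl)-1,1,1-trifluoro-N-(trifluoromethylsulfonyl)methanesulfonamide, FC(F)(F)S(=O)(=O)N(c1ccc(Cl)cn1)S(=O)(=O)C(F)(F)F
Why: Double O-triflation of the potassium phenoxide and of the kinetic potassium enolate of the methyl ketone turns the extra C5 oxygen and the ketone oxygen into leaving groups for palladium, and the benzylic stereocentres are not deprotonated at −78 °C.

Step 6
Reactants: 7 (2R,3R)-6-(benzyloxy)-2-[4-(benzyloxy)phenyl]-3-[3,5-bis(benzyloxy)phenyl]-4-[1-(triflyloxy)ethenyl]-2,3-dihydro-1-benzofuran-5-yl triflate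
Product: 8 (2R,3R)-6-(benzyloxy)-2-[4-(benzyloxy)phenyl]-3-[3,5-bis(benzyloxy)phenyl]-4-ethenyl-2,3-dihydro-1-benzofuran
Conditions: Pd(OAc)2 (10 mol %), 1,1'-bis(diphenylphosphino)ferrocene (12 mol %), HCO2H, Et3N, DMF, 70 °C
Reagents that add atoms: none
Why: Palladium-catalysed formate reduction of aryl and vinyl triflates (oxidative addition to zerovalent palladium, triflate–formate exchange, loss of CO2, C–H reductive elimination) replaces both C–OTf bonds by C–H, leaving C5 unsubstituted and C4 with a vinyl group, while benzyl ethers and stereocentres are untouched.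

Step 7
Reactants: 8 (2R,3R)-6-(benzyloxy)-2-[4-(benzyloxy)phenyl]-3-[3,5-bis(benzyloxy)phenyl]-4-ethenyl-2,3-dihydro-1-benzofuran; 9 1-(benzyloxy)-4-bromobenzene
Product: 10 (2R,3R)-6-(benzyloxy)-2-[4-(benzyloxy)phenyl]-3-[3,5-bis(benzyloxy)phenyl]-4-{(E)-2-[4-(benzyloxy)phenyl]ethenyl}-2,3-dihydro-1-benzofuran
Conditions: Pd(OAc)2 (5 mol %), P(o-tolyl)3 (10 mol %), Et3N, DMF, 100 °C
Reagents that add atoms: none
Why: Mizoroki–Heck reaction, in which the arylpalladium species from 9 adds to the terminal vinyl carbon and syn β-hydride elimination gives the E-stilbene; no stereocentre is formed or touched.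

Step 8
Reactants: 10 (2R,3R)-6-(benzyloxy)-2-[4-(benzyloxy)phenyl]-3-[3,5-bis(benzyloxy)phenyl]-4-{(E)-2-[4-(benzyloxy)phenyl]ethenyl}-2,3-dihydro-1-benzofuran; 5 2-acetyl-6-(benzyloxy)cyclohexa-2,5-diene-1,4-dione
Product: 11 1-[(2S,3S)-3-(A-yl)-6-(benzyloxy)-2-[4-(benzyloxy)phenyl]-5-hydroxy-2,3-dihydro-1-benzofuran-4-yl]ethan-1-one
Conditions: Cu(OTf)2 (10 mol %), 2,2'-(propane-2,2-diyl)bis[(4R)-4-tert-butyl-4,5-dihydro-1,3-oxazole] (11 mol %), 4 Å molecular sieves, CH2Cl2, −78 to −40 °C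
Reagents that add atoms: none
Why: Same copper-catalysed quinone–alkene formal [3+2] cycloaddition as in step 4, in which the alkene of 10 reacts through the carbon bound to the ring A arene because the other carbon is 4-benzyloxybenzylic, the enantiomeric ligand sets C3 of ring B (S) under catalyst control and the ring closure sets C2 (S) trans to it.

Step 9
Reactants: 11 1-[(2S,3S)-3-(A-yl)-6-(benzyloxy)-2-[4-(benzyloxy)phenyl]-5-hydroxy-2,3-dihydro-1-benzofuran-4-yl]ethan-1-one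
Product: 12 (2S,3S)-3-(A-yl)-6-(benzyloxy)-2-[4-(benzyloxy)phenyl]-4-[1-(triflyloxy)ethenyl]-2,3-dihydro-1-benzofuran-5-yl triflate
Conditions: KN(SiMe3)2 (2.4 equiv), THF, −78 °C; then N-(5-chloropyridin-2-yl)-1,1,1-trifluoro-N-(trifluoromethylsulfonyl)methanesulfonamide (2.5 equiv), −78 to 0 °C; NH4Cl work-up
Reagents that add atoms: N-(5-chloropyridin-2-yl)-1,1,1-trifluoro-N-(trifluoromethylsulfonyl)methanesulfonamide, FC(F)(F)S(=O)(=O)N(c1ccc(Cl)cn1)S(=O)(=O)C(F)(F)F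
Why: Double O-triflation of phenoxide and methyl ketone enolate as in step 5, with the four benzylic stereocentres inert to the amide base at −78 °C.

Step 10
Reactants: 12 (2S,3S)-3-(A-yl)-6-(benzyloxy)-2-[4-(benzyloxy)phenyl]-4-[1-(triflyloxy)ethenyl]-2,3-dihydro-1-benzofuran-5-yl triflate
Product: 13 (2S,3S)-3-(A-yl)-6-(benzyloxy)-2-[4-(benzyloxy)phenyl]-4-ethenyl-2,3-dihydro-1-benzofuran
Conditions: Pd(OAc)2 (10 mol %), 1,1'-bis(diphenylphosphino)ferrocene (12 mol %), HCO2H, Et3N, DMF, 70 °C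
Reagents that add atoms: none
Why: Palladium-catalysed formate reduction of the aryl and vinyl triflates as in step 6, which leaves C5 of ring B unsubstituted and C4 with a vinyl group.

Step 11
Reactants: 13 (2S,3S)-3-(A-yl)-6-(benzyloxy)-2-[4-(benzyloxy)phenyl]-4-ethenyl-2,3-dihydro-1-benzofuran; 9 1-(benzyloxy)-4-bromobenzene
Product: 14 (2S,3S)-3-(A-yl)-6-(benzyloxy)-2-[4-(benzyloxy)phenyl]-4-{(E)-2-[4-(benzyloxy)phenyl]ethenyl}-2,3-dihydro-1-benzofuran
Conditions: Pd(OAc)2 (5 mol %), P(o-tolyl)3 (10 mol %), Et3N, DMF, 100 °C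
Reagents that add atoms: none
Why: Mizoroki–Heck arylation of the terminal vinyl carbon with syn β-hydride elimination gives the E-stilbene as in step 7; no stereocentre is formed or touched.

Step 12
Reactants: 14 (2S,3S)-3-(A-yl)-6-(benzyloxy)-2-[4-(benzyloxy)phenyl]-4-{(E)-2-[4-(benzyloxy)phenyl]ethenyl}-2,3-dihydro-1-benzofuran; 5 2-acetyl-6-(benzyloxy)cyclohexa-2,5-diene-1,4-dione
Product: 15 1-[(2R,3R)-3-(BA-yl)-6-(benzyloxy)-2-[4-(benzyloxy)phenyl]-5-hydroxy-2,3-dihydro-1-benzofuran-4-yl]ethan-1-one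
Conditions: Cu(OTf)2 (10 mol %), 2,2'-(propane-2,2-diyl)bis[(4S)-4-tert-butyl-4,5-dihydro-1,3-oxazole] (11 mol %), 4 Å molecular sieves, CH2Cl2, −78 to −40 °C
Reagents that add atoms: none
Why: Third use of the copper-catalysed quinone–alkene formal [3+2] cycloaddition, in which the alkene carbon bound to the ring B arene attacks quinone C3, the (4S,4'S)-ligand sets C3 of ring C (R) under catalyst control and the ring closure sets C2 (R) trans to it.

Step 13
Reactants: 15 1-[(2R,3R)-3-(BA-yl)-6-(benzyloxy)-2-[4-(benzyloxy)phenyl]-5-hydroxy-2,3-dihydro-1-benzofuran-4-yl]ethan-1-one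
Product: 16 (2R,3R)-3-(BA-yl)-6-(benzyloxy)-2-[4-(benzyloxy)phenyl]-4-[1-(triflyloxy)ethenyl]-2,3-dihydro-1-benzofuran-5-yl triflate
Conditions: KN(SiMe3)2 (2.4 equiv), THF, −78 °C; then N-(5-chloropyridin-2-yl)-1,1,1-trifluoro-N-(trifluoromethylsulfonyl)methanesulfonamide (2.5 equiv), −78 to 0 °C; NH4Cl work-up
Reagents that add atoms: N-(5-chloropyridin-2-yl)-1,1,1-trifluoro-N-(trifluoromethylsulfonyl)methanesulfonamide, FC(F)(F)S(=O)(=O)N(c1ccc(Cl)cn1)S(=O)(=O)C(F)(F)F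
Why: Double O-triflation of phenoxide and methyl ketone enolate as in steps 5 and 9, with the six benzylic stereocentres inert at −78 °C.

Step 14
Reactants: 16 (2R,3R)-3-(BA-yl)-6-(benzyloxy)-2-[4-(benzyloxy)phenyl]-4-[1-(triflyloxy)ethenyl]-2,3-dihydro-1-benzofuran-5-yl triflate
Product: 17 (2R,3R)-3-(BA-yl)-6-(benzyloxy)-2-[4-(benzyloxy)phenyl]-4-ethenyl-2,3-dihydro-1-benzofuran
Conditions: Pd(OAc)2 (10 mol %), 1,1'-bis(diphenylphosphino)ferrocene (12 mol %), HCO2H, Et3N, DMF, 70 °C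
Reagents that add atoms: none
Why: Palladium-catalysed formate reduction of the aryl and vinyl triflates as in steps 6 and 10, which leaves C5 of ring C unsubstituted and C4 with a vinyl group.

Step 15
Reactants: 17 (2R,3R)-3-(BA-yl)-6-(benzyloxy)-2-[4-(benzyloxy)phenyl]-4-ethenyl-2,3-dihydro-1-benzofuran; 18 1,2-bis(benzyloxy)-4-bromobenzene
Product: 19 (2R,3R)-3-(BA-yl)-6-(benzyloxy)-2-[4-(benzyloxy)phenyl]-4-{(E)-2-[3,4-bis(benzyloxy)phenyl]ethenyl}-2,3-dihydro-1-benzofuran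
Conditions: Pd(OAc)2 (5 mol %), P(o-tolyl)3 (10 mol %), Et3N, DMF, 100 °C
Reagents that add atoms: none
Why: Mizoroki–Heck arylation of the terminal vinyl carbon with syn β-hydride elimination installs the protected catechol ring and the E-alkene; no stereocentre is formed or touched.

Step 16
Reactants: 19 (2R,3R)-3-(BA-yl)-6-(benzyloxy)-2-[4-(benzyloxy)phenyl]-4-{(E)-2-[3,4-bis(benzyloxy)phenyl]ethenyl}-2,3-dihydro-1-benzofuran
Product: 20 CNP0099535.1
Conditions: BCl3 (1 M in CH2Cl2, 3 equiv per ether), pentamethylbenzene (4 equiv per ether), CH2Cl2, −78 °C; then MeOH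
Reagents that add atoms: none
Why: Lewis acid debenzylation with a non-basic cation scavenger, in which BCl3 should cleave the ten aryl benzyl ethers at low temperature while pentamethylbenzene traps the benzyl cations, so that the alkene is not reduced, the electron-rich rings are not benzylated and the trans ring stereocentres (the thermodynamically preferred ones) are not expected to change.

**Compound list**

1 | resveratrol, (E)-5-[2-(4-hydroxyphenyl)ethenyl]benzene-1,3-diol | Oc1ccc(/C=C/c2cc(O)cc(O)c2)cc1 | starting material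
2 | (E)-1,3-bis(benzyloxy)-5-{2-[4-(benzyloxy)phenyl]ethenyl}benzene | c1ccccc1COc1ccc(/C=C/c2cc(OCc3ccccc3)cc(OCc3ccccc3)c2)cc1 | intermediate
3 | 1-(3,5-dihydroxyphenyl)ethan-1-one | CC(=O)c1cc(O)cc(O)c1 | starting material
4 | 1-[3-(benzyloxy)-5-hydroxyphenyl]ethan-1-one | CC(=O)c1cc(O)cc(OCc2ccccc2)c1 | intermediate
5 | 2-acetyl-6-(benzyloxy)cyclohexa-2,5-diene-1,4-dione | CC(=O)C1=CC(=O)C=C(OCc2ccccc2)C1=O | intermediate
6 | 1-{(2R,3R)-6-(benzyloxy)-2-[4-(benzyloxy)phenyl]-3-[3,5-bis(benzyloxy)phenyl]-5-hydroxy-2,3-dihydro-1-benzofuran-4-yl}ethan-1-one | CC(=O)c1c(O)c(OCc2ccccc2)cc2c1[C@@H](c1cc(OCc3ccccc3)cc(OCc3ccccc3)c1)[C@H](c1ccc(OCc3ccccc3)cc1)O2 | intermediate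
7 | (2R,3R)-6-(benzyloxy)-2-[4-(benzyloxy)phenyl]-3-[3,5-bis(benzyloxy)phenyl]-4-[1-(triflyloxy)ethenyl]-2,3-dihydro-1-benzofuran-5-yl triflate | C=C(OS(=O)(=O)C(F)(F)F)c1c(OS(=O)(=O)C(F)(F)F)c(OCc2ccccc2)cc2c1[C@@H](c1cc(OCc3ccccc3)cc(OCc3ccccc3)c1)[C@H](c1ccc(OCc3ccccc3)cc1)O2 | intermediate
8 | (2R,3R)-6-(benzyloxy)-2-[4-(benzyloxy)phenyl]-3-[3,5-bis(benzyloxy)phenyl]-4-ethenyl-2,3-dihydro-1-benzofuran | C=Cc1cc(OCc2ccccc2)cc2c1[C@@H](c1cc(OCc3ccccc3)cc(OCc3ccccc3)c1)[C@H](c1ccc(OCc3ccccc3)cc1)O2 | intermediate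
9 | 1-(benzyloxy)-4-bromobenzene | Brc1ccc(OCc2ccccc2)cc1 | starting material
10 | (2R,3R)-6-(benzyloxy)-2-[4-(benzyloxy)phenyl]-3-[3,5-bis(benzyloxy)phenyl]-4-{(E)-2-[4-(benzyloxy)phenyl]ethenyl}-2,3-dihydro-1-benzofuran | c1ccccc1COc1ccc(/C=C/c2cc(OCc3ccccc3)cc3c2[C@@H](c2cc(OCc4ccccc4)cc(OCc4ccccc4)c2)[C@H](c2ccc(OCc4ccccc4)cc2)O3)cc1 | intermediate
11 | 1-[(2S,3S)-3-(A-yl)-6-(benzyloxy)-2-[4-(benzyloxy)phenyl]-5-hydroxy-2,3-dihydro-1-benzofuran-4-yl]ethan-1-one | c1ccccc1COc1ccc([C@H]2Oc3cc(OCc4ccccc4)c(O)c(C(C)=O)c3[C@@H]2c2cc(OCc3ccccc3)cc3c2[C@@H](c2cc(OCc4ccccc4)cc(OCc4ccccc4)c2)[C@H](c2ccc(OCc4ccccc4)cc2)O3)cc1 | intermediate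
12 | (2S,3S)-3-(A-yl)-6-(benzyloxy)-2-[4-(benzyloxy)phenyl]-4-[1-(triflyloxy)ethenyl]-2,3-dihydro-1-benzofuran-5-yl triflate | c1ccccc1COc1ccc([C@H]2Oc3cc(OCc4ccccc4)c(OS(=O)(=O)C(F)(F)F)c(C(=C)OS(=O)(=O)C(F)(F)F)c3[C@@H]2c2cc(OCc3ccccc3)cc3c2[C@@H](c2cc(OCc4ccccc4)cc(OCc4ccccc4)c2)[C@H](c2ccc(OCc4ccccc4)cc2)O3)cc1 | intermediate
13 | (2S,3S)-3-(A-yl)-6-(benzyloxy)-2-[4-(benzyloxy)phenyl]-4-ethenyl-2,3-dihydro-1-benzofuran | c1ccccc1COc1ccc([C@H]2Oc3cc(OCc4ccccc4)cc(C=C)c3[C@@H]2c2cc(OCc3ccccc3)cc3c2[C@@H](c2cc(OCc4ccccc4)cc(OCc4ccccc4)c2)[C@H](c2ccc(OCc4ccccc4)cc2)O3)cc1 | intermediate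
14 | (2S,3S)-3-(A-yl)-6-(benzyloxy)-2-[4-(benzyloxy)phenyl]-4-{(E)-2-[4-(benzyloxy)phenyl]ethenyl}-2,3-dihydro-1-benzofuran | c1ccccc1COc1ccc([C@H]2Oc3cc(OCc4ccccc4)cc(/C=C/c4ccc(OCc5ccccc5)cc4)c3[C@@H]2c2cc(OCc3ccccc3)cc3c2[C@@H](c2cc(OCc4ccccc4)cc(OCc4ccccc4)c2)[C@H](c2ccc(OCc4ccccc4)cc2)O3)cc1 | intermediate
15 | 1-[(2R,3R)-3-(BA-yl)-6-(benzyloxy)-2-[4-(benzyloxy)phenyl]-5-hydroxy-2,3-dihydro-1-benzofuran-4-yl]ethan-1-one | c1ccccc1COc1ccc([C@H]2Oc3cc(OCc4ccccc4)cc([C@@H]4c5c(C(C)=O)c(O)c(OCc6ccccc6)cc5O[C@H]4c4ccc(OCc5ccccc5)cc4)c3[C@@H]2c2cc(OCc3ccccc3)cc3c2[C@@H](c2cc(OCc4ccccc4)cc(OCc4ccccc4)c2)[C@H](c2ccc(OCc4ccccc4)cc2)O3)cc1 | intermediate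
16 | (2R,3R)-3-(BA-yl)-6-(benzyloxy)-2-[4-(benzyloxy)phenyl]-4-[1-(triflyloxy)ethenyl]-2,3-dihydro-1-benzofuran-5-yl triflate | c1ccccc1COc1ccc([C@H]2Oc3cc(OCc4ccccc4)cc([C@@H]4c5c(C(=C)OS(=O)(=O)C(F)(F)F)c(OS(=O)(=O)C(F)(F)F)c(OCc6ccccc6)cc5O[C@H]4c4ccc(OCc5ccccc5)cc4)c3[C@@H]2c2cc(OCc3ccccc3)cc3c2[C@@H](c2cc(OCc4ccccc4)cc(OCc4ccccc4)c2)[C@H](c2ccc(OCc4ccccc4)cc2)O3)cc1 | intermediate
17 | (2R,3R)-3-(BA-yl)-6-(benzyloxy)-2-[4-(benzyloxy)phenyl]-4-ethenyl-2,3-dihydro-1-benzofuran | c1ccccc1COc1ccc([C@H]2Oc3cc(OCc4ccccc4)cc([C@@H]4c5c(C=C)cc(OCc6ccccc6)cc5O[C@H]4c4ccc(OCc5ccccc5)cc4)c3[C@@H]2c2cc(OCc3ccccc3)cc3c2[C@@H](c2cc(OCc4ccccc4)cc(OCc4ccccc4)c2)[C@H](c2ccc(OCc4ccccc4)cc2)O3)cc1 | intermediate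
18 | 1,2-bis(benzyloxy)-4-bromobenzene | Brc1ccc(OCc2ccccc2)c(OCc2ccccc2)c1 | starting material
19 | (2R,3R)-3-(BA-yl)-6-(benzyloxy)-2-[4-(benzyloxy)phenyl]-4-{(E)-2-[3,4-bis(benzyloxy)phenyl]ethenyl}-2,3-dihydro-1-benzofuran (deca-O-benzyl ether of the target) | c1ccccc1COc1ccc([C@H]2Oc3cc(OCc4ccccc4)cc([C@@H]4c5c(/C=C/c6ccc(OCc7ccccc7)c(OCc7ccccc7)c6)cc(OCc6ccccc6)cc5O[C@H]4c4ccc(OCc5ccccc5)cc4)c3[C@@H]2c2cc(OCc3ccccc3)cc3c2[C@@H](c2cc(OCc4ccccc4)cc(OCc4ccccc4)c2)[C@H](c2ccc(OCc4ccccc4)cc2)O3)cc1 | intermediate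
20 | CNP0099535.1, 4-{(E)-2-[(2R,3R)-6-hydroxy-2-(4-hydroxyphenyl)-3-{(2S,3S)-6-hydroxy-2-(4-hydroxyphenyl)-3-[(2R,3R)-3-(3,5-dihydroxyphenyl)-6-hydroxy-2-(4-hydroxyphenyl)-2,3-dihydro-1-benzofuran-4-yl]-2,3-dihydro-1-benzofuran-4-yl}-2,3-dihydro-1-benzofuran-4-yl]ethenyl}benzene-1,2-diol | Oc1ccc([C@H]2Oc3cc(O)cc([C@@H]4c5c(/C=C/c6ccc(O)c(O)c6)cc(O)cc5O[C@H]4c4ccc(O)cc4)c3[C@@H]2c2cc(O)cc3c2[C@@H](c2cc(O)cc(O)c2)[C@H](c2ccc(O)cc2)O3)cc1 | target

**Step count and risks**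

Total step count: 16. Longest linear sequence: 15 steps (steps 2 to 16, from 3 to 20).

Steps most likely to fail:

1. Step 4. The chelated acetylquinone may close through the acetyl oxygen (hetero-Diels–Alder mode) or react by an uncatalysed background path, so that enantioface selectivity at the alkene is lost. The fallback sets out from 2 and uses the quinone ester class, for which the copper-catalysed enantioselective cycloaddition with aryl alkenes has the closest precedent. Bought methyl 3-(benzyloxy)-5-hydroxybenzoate is oxidised with K2[ON(SO3)2] to methyl 5-(benzyloxy)-3,6-dioxocyclohexa-1,4-diene-1-carboxylate F1. Cycloaddition of F1 with 2 under the conditions of step 4 should give methyl (2R,3R)-6-(benzyloxy)-2-[4-(benzyloxy)phenyl]-3-[3,5-bis(benzyloxy)phenyl]-5-hydroxy-2,3-dihydro-1-benzofuran-4-carboxylate F2. Tf2O and pyridine convert it into the 5-triflate, methyl (2R,3R)-6-(benzyloxy)-2-[4-(benzyloxy)phenyl]-3-[3,5-bis(benzyloxy)phenyl]-5-(triflyloxy)-2,3-dihydro-1-benzofuran-4-carboxylate F3. Reduction with Pd(OAc)2, 1,1'-bis(diphenylphosphino)ferrocene, HCO2H and Et3N gives methyl (2R,3R)-6-(benzyloxy)-2-[4-(benzyloxy)phenyl]-3-[3,5-bis(benzyloxy)phenyl]-2,3-dihydro-1-benzofuran-4-carboxylate F4. Reduction with i-Bu2AlH gives [(2R,3R)-6-(benzyloxy)-2-[4-(benzyloxy)phenyl]-3-[3,5-bis(benzyloxy)phenyl]-2,3-dihydro-1-benzofuran-4-yl]methanol F5, and MnO2 oxidises it to (2R,3R)-6-(benzyloxy)-2-[4-(benzyloxy)phenyl]-3-[3,5-bis(benzyloxy)phenyl]-2,3-dihydro-1-benzofuran-4-carbaldehyde F6. Wittig methylenation (Ph3PCH3Br, KOt-Bu, THF) brings the sequence back to the route at 8.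

2. Step 8 (the same holds for step 12). The ring A stereocentres sit next to the reacting alkene and may oppose the ligand (mismatched double stereodifferentiation), giving poor facial selectivity. The fallback sets out from 10 and 5 and gives up catalyst control: the cycloaddition is run with achiral Sc(OTf)3 in CH2Cl2, which should give 11 together with its ring B diastereomer, 1-[(2R,3R)-3-(A-yl)-6-(benzyloxy)-2-[4-(benzyloxy)phenyl]-5-hydroxy-2,3-dihydro-1-benzofuran-4-yl]ethan-1-one F7. Because ring A is already enantiopure the two are diastereomers, are separated by chromatography, and 11 comes back to the route at step 9.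

3. Step 16. Acid formed during the cleavage of ten ethers may protonate the electron-rich catechol stilbene and lead to cyclisation onto a neighbouring resorcinol ring, and cleavage may be incomplete. The fallback sets out from 17, so that the catechol stilbene is installed only after the Lewis acid step. Debenzylation of 17 (BCl3, pentamethylbenzene, CH2Cl2, −78 °C) should give the octaphenol 5-[(2R,3R)-4-{(2S,3S)-3-[(2R,3R)-4-ethenyl-6-hydroxy-2-(4-hydroxyphenyl)-2,3-dihydro-1-benzofuran-3-yl]-6-hydroxy-2-(4-hydroxyphenyl)-2,3-dihydro-1-benzofuran-4-yl}-6-hydroxy-2-(4-hydroxyphenyl)-2,3-dihydro-1-benzofuran-3-yl]benzene-1,3-diol F8. A Mizoroki–Heck reaction (Pd(OAc)2, P(o-tolyl)3, Et3N, DMF) with 4-bromo-1,2-phenylene diacetate F9, made from 4-bromocatechol with Ac2O and pyridine, gives the 3,4-di-O-acetate of the target F10. Mild methanolysis (K2CO3, MeOH, argon), which also removes any acetyl group that has moved to another phenol, comes back to the route at 20.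

**Further compounds**

F1 | step 4 | methyl 5-(benzyloxy)-3,6-dioxocyclohexa-1,4-diene-1-carboxylate | COC(=O)C1=CC(=O)C=C(OCc2ccccc2)C1=O
F2 | step 4 | methyl (2R,3R)-6-(benzyloxy)-2-[4-(benzyloxy)phenyl]-3-[3,5-bis(benzyloxy)phenyl]-5-hydroxy-2,3-dihydro-1-benzofuran-4-carboxylate | COC(=O)c1c(O)c(OCc2ccccc2)cc2c1[C@@H](c1cc(OCc3ccccc3)cc(OCc3ccccc3)c1)[C@H](c1ccc(OCc3ccccc3)cc1)O2
F3 | step 4 | methyl (2R,3R)-6-(benzyloxy)-2-[4-(benzyloxy)phenyl]-3-[3,5-bis(benzyloxy)phenyl]-5-(triflyloxy)-2,3-dihydro-1-benzofuran-4-carboxylate | COC(=O)c1c(OS(=O)(=O)C(F)(F)F)c(OCc2ccccc2)cc2c1[C@@H](c1cc(OCc3ccccc3)cc(OCc3ccccc3)c1)[C@H](c1ccc(OCc3ccccc3)cc1)O2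
F4 | step 4 | methyl (2R,3R)-6-(benzyloxy)-2-[4-(benzyloxy)phenyl]-3-[3,5-bis(benzyloxy)phenyl]-2,3-dihydro-1-benzofuran-4-carboxylate | COC(=O)c1cc(OCc2ccccc2)cc2c1[C@@H](c1cc(OCc3ccccc3)cc(OCc3ccccc3)c1)[C@H](c1ccc(OCc3ccccc3)cc1)O2
F5 | step 4 | [(2R,3R)-6-(benzyloxy)-2-[4-(benzyloxy)phenyl]-3-[3,5-bis(benzyloxy)phenyl]-2,3-dihydro-1-benzofuran-4-yl]methanol | OCc1cc(OCc2ccccc2)cc2c1[C@@H](c1cc(OCc3ccccc3)cc(OCc3ccccc3)c1)[C@H](c1ccc(OCc3ccccc3)cc1)O2
F6 | step 4 | (2R,3R)-6-(benzyloxy)-2-[4-(benzyloxy)phenyl]-3-[3,5-bis(benzyloxy)phenyl]-2,3-dihydro-1-benzofuran-4-carbaldehyde | O=Cc1cc(OCc2ccccc2)cc2c1[C@@H](c1cc(OCc3ccccc3)cc(OCc3ccccc3)c1)[C@H](c1ccc(OCc3ccccc3)cc1)O2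
F7 | step 8 | 1-[(2R,3R)-3-(A-yl)-6-(benzyloxy)-2-[4-(benzyloxy)phenyl]-5-hydroxy-2,3-dihydro-1-benzofuran-4-yl]ethan-1-one | c1ccccc1COc1ccc([C@@H]2Oc3cc(OCc4ccccc4)c(O)c(C(C)=O)c3[C@H]2c2cc(OCc3ccccc3)cc3c2[C@@H](c2cc(OCc4ccccc4)cc(OCc4ccccc4)c2)[C@H](c2ccc(OCc4ccccc4)cc2)O3)cc1
F8 | step 16 | 5-[(2R,3R)-4-{(2S,3S)-3-[(2R,3R)-4-ethenyl-6-hydroxy-2-(4-hydroxyphenyl)-2,3-dihydro-1-benzofuran-3-yl]-6-hydroxy-2-(4-hydroxyphenyl)-2,3-dihydro-1-benzofuran-4-yl}-6-hydroxy-2-(4-hydroxyphenyl)-2,3-dihydro-1-benzofuran-3-yl]benzene-1,3-diol | Oc1ccc([C@H]2Oc3cc(O)cc([C@@H]4c5c(C=C)cc(O)cc5O[C@H]4c4ccc(O)cc4)c3[C@@H]2c2cc(O)cc3c2[C@@H](c2cc(O)cc(O)c2)[C@H](c2ccc(O)cc2)O3)cc1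
F9 | step 16 | 4-bromo-1,2-phenylene diacetate | CC(=O)Oc1ccc(Br)cc1OC(C)=O
F10 | step 16 | 3,4-di-O-acetate of the target on the catechol ring | Oc1ccc([C@H]2Oc3cc(O)cc([C@@H]4c5c(/C=C/c6ccc(OC(C)=O)c(OC(C)=O)c6)cc(O)cc5O[C@H]4c4ccc(O)cc4)c3[C@@H]2c2cc(O)cc3c2[C@@H](c2cc(O)cc(O)c2)[C@H](c2ccc(O)cc2)O3)cc1
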